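## Retrosynthetic overview

1. The quinone is unmasked last from hydroquinone dimethyl ether 35 with CAN; the (3Z)-alkylidene comes from a stereospecific syn-dehydration of the syn-β-hydroxy lactone 33.
2. The δ-lactone, the only ring built in the route, closes after the fragment coupling: desilylation of aldol adduct 31 lets the δ-hydroxyl displace the oxazolidinone.
3. Key C–C bond (C3–C1'): intermolecular Evans boron syn-aldol between imide 28 and aldehyde 16.
4. Imide 28 comes from a CBS reduction of isopropenyl ketone 21 (sets 6R), itself from the Weinreb amide of methyl glutaryl chloride and isopropenylmagnesium bromide.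
5. Aldehyde 16 comes from periodate cleavage of epoxide 15, made from the aryl bromide 5 (ex o-cresol) and 10,11-epoxyfarnesyl bromide 12 (ex E,E-farnesol); the aromatic ring is carried through from o-cresol.

Assumption: the C10 centre of the epoxyfarnesyl series (8–12 and 15) is destroyed in step 10, so these compounds are carried as racemates and drawn without a descriptor at that carbon.

## Route

**Step 1**
Reactants: 1 o-cresol
Product: 2 2,4-dibromo-6-methylphenol
Conditions: Br2 (2.05 equiv), AcOH, 0 °C → rt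
Reagents that add atoms: bromine, BrBr
Why: Electrophilic aromatic bromination, with the phenol OH directing to its free ortho and para positions.

**Step 2**
Reactants: 2 2,4-dibromo-6-methylphenol
Product: 3 2-bromo-6-methyl-1,4-benzoquinone
Conditions: CrO3, AcOH/H2O/MeCN, 65 °C
Reagents that add atoms: water, O
Why: Chromic acid oxidation of a para-halophenol to the p-quinone, in which water attacks the oxidised ring para to oxygen and the para bromine is expelled while the ortho bromine stays.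

**Step 3**
Reactants: 3 2-bromo-6-methyl-1,4-benzoquinone
Product: 4 2-bromo-6-methylbenzene-1,4-diol
Conditions: Na2S2O4, Et2O/H2O, rt
Reagents that add atoms: none
Why: Dithionite reduction of a quinone to its hydroquinone is fast and leaves the aryl bromide alone.

**Step 4**
Reactants: 4 2-bromo-6-methylbenzene-1,4-diol
Product: 5 1-bromo-2,5-dimethoxy-3-methylbenzene
Conditions: MeI, K2CO3, acetone, reflux, N2
Reagents that add atoms: iodomethane, CI
Why: Williamson ether synthesis on both phenols gives a masked quinone that tolerates organolithium, boron enolate and fluoride chemistry.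

**Step 5**
Reactants: 6 (2E,6E)-farnesol
Product: 7 (2E,6E)-farnesyl acetate
Conditions: Ac2O, pyridine, DMAP (cat.), CH2Cl2, 0 °C → rt
Reagents that add atoms: acetic anhydride, CC(=O)OC(C)=O
Why: DMAP-catalysed acylation protects the allylic alcohol and deactivates the 2,3-alkene toward the electrophile of step 6.

**Step 6**
Reactants: 7 (2E,6E)-farnesyl acetate
Product: 8 (2E,6E)-10-bromo-11-hydroxy-3,7,11-trimethyldodeca-2,6-dien-1-yl acetate (racemic)
Conditions: NBS (1.1 equiv), THF/H2O, 0 °C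
Reagents that add atoms: N-bromosuccinimide, O=C1CCC(=O)N1Br; water, O
Why: van Tamelen terminal bromohydrin formation, in which the coiled chain in aqueous THF exposes the terminal trisubstituted alkene and water opens the bromonium ion at the tertiary carbon.

**Step 7**
Reactants: 8 (2E,6E)-10-bromo-11-hydroxy-3,7,11-trimethyldodeca-2,6-dien-1-yl acetate
Product: 10 (2E,6E)-10,11-epoxy-3,7,11-trimethyldodeca-2,6-dien-1-ol (racemic), via epoxyfarnesyl acetate 9 (not isolated)
Conditions: K2CO3 (3 equiv), MeOH, rt, 12 h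
Reagents that add atoms: none
Why: Intramolecular Williamson SN2 closes the epoxide and carbonate-catalysed transesterification then removes the acetate in the same pot.

**Step 8**
Reactants: 10 (2E,6E)-10,11-epoxy-3,7,11-trimethyldodeca-2,6-dien-1-ol
Product: 12 (2E,6E)-1-bromo-10,11-epoxy-3,7,11-trimethyldodeca-2,6-diene (racemic), via allylic mesylate 11 (not isolated)
Conditions: MsCl, Et3N, THF, −45 °C; then LiBr, THF, 0 °C
Reagents that add atoms: lithium bromide, [Li+].[Br-]
Why: Mesylation followed by SN2 displacement with bromide at the primary allylic carbon occurs without allylic transposition, E/Z erosion or epoxide opening at low temperature.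

**Step 9**
Reactants: 5 1-bromo-2,5-dimethoxy-3-methylbenzene; 12 (2E,6E)-1-bromo-10,11-epoxy-3,7,11-trimethyldodeca-2,6-diene
Product: 15 1-[(2E,6E)-10,11-epoxy-3,7,11-trimethyldodeca-2,6-dien-1-yl]-2,5-dimethoxy-3-methylbenzene (racemic), via aryllithium 13 (not isolated), via arylcopper 14 (not isolated)
Conditions: n-BuLi, THF, −78 °C; CuBr·SMe2, −78 → −40 °C; then 12, −78 → 0 °C
Reagents that add atoms: none
Why: Bromine–lithium exchange, transmetallation to copper and SN2 allylic substitution, with attack at the unhindered primary carbon retaining the 2E geometry and leaving the hindered trisubstituted epoxide untouched.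

**Step 10**
Reactants: 15 1-[(2E,6E)-10,11-epoxy-3,7,11-trimethyldodeca-2,6-dien-1-yl]-2,5-dimethoxy-3-methylbenzene
Product: 16 (4E,8E)-10-(2,5-dimethoxy-3-methylphenyl)-4,8-dimethyldeca-4,8-dienal
Conditions: H5IO6 (1.2 equiv), THF/Et2O, 0 °C
Reagents that add atoms: none
Why: Periodic acid hydrolyses the epoxide to the diol and cleaves it (Malaprade glycol cleavage) to the trisnor aldehyde, whose oxygen is the former epoxide oxygen, without touching the alkenes or aryl ethers.

**Step 11**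
Reactants: 17 methyl 5-chloro-5-oxopentanoate
Product: 18 methyl 5-[methoxy(methyl)amino]-5-oxopentanoate
Conditions: MeNH(OMe)·HCl, pyridine, CH2Cl2, 0 °C → rt
Reagents that add atoms: N,O-dimethylhydroxylamine hydrochloride, CNOC.Cl
Why: Weinreb amide formation by acylation of the amine with the acid chloride is far faster than any reaction at the methyl ester.

**Step 12**
Reactants: 18 methyl 5-[methoxy(methyl)amino]-5-oxopentanoate; 19 isopropenylmagnesium bromide
Product: 21 methyl 6-methyl-5-oxohept-6-enoate, via magnesium hemiaminal chelate 20 (not isolated)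
Conditions: 19 (1.3 equiv), THF, −78 → −20 °C; inverse quench into cold 1 M HCl
Reagents that add atoms: none
Why: Weinreb ketone synthesis, in which a single Grignard addition gives a stable five-membered magnesium chelate that collapses to the enone only on acidic quench, while the methyl ester is not attacked at low temperature.

**Step 13**
Reactants: 21 methyl 6-methyl-5-oxohept-6-enoate
Product: 23 methyl (5R)-5-hydroxy-6-methylhept-6-enoate, via catecholboryl ether 22 (not isolated)
Conditions: (S)-Me-CBS (0.2 equiv), catecholborane (1.8 equiv), toluene, −78 °C; MeOH, then NaHCO3 wash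
Reagents that add atoms: none
Why: Corey–Bakshi–Shibata reduction, in which the ketone binds the (S)-oxazaborolidine with the larger isopropenyl group away from the catalyst so that hydride reaches the Si face, setting the (R)-carbinol by 1,2-reduction only.

**Step 14**
Reactants: 23 methyl (5R)-5-hydroxy-6-methylhept-6-enoate
Product: 24 methyl (5R)-5-(tert-butyldimethylsilyloxy)-6-methylhept-6-enoate
Conditions: TBSCl, imidazole, DMF, 0 °C → rt (23 used directly)
Reagents that add atoms: tert-butyldimethylsilyl chloride, CC(C)(C)[Si](C)(C)Cl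
Why: Imidazole-promoted silyl ether formation caps the allylic alcohol before it can lactonise and makes it inert to the enolisation of step 17.

**Step 15**
Reactants: 24 methyl (5R)-5-(tert-butyldimethylsilyloxy)-6-methylhept-6-enoate
Product: 25 (5R)-5-(tert-butyldimethylsilyloxy)-6-methylhept-6-enoic acid
Conditions: LiOH·H2O, THF/MeOH/H2O, rt; 1 M HCl to pH 3–4, 0 °C
Reagents that add atoms: lithium hydroxide, [Li+].[OH-]
Why: Saponification of the methyl ester (BAc2) leaves the secondary TBS ether and the stereocentre untouched.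

**Step 16**
Reactants: 25 (5R)-5-(tert-butyldimethylsilyloxy)-6-methylhept-6-enoic acid; 26 (4S)-4-benzyl-1,3-oxazolidin-2-one
Product: 28 (4S)-4-benzyl-3-[(5R)-5-(tert-butyldimethylsilyloxy)-6-methylhept-6-enoyl]-1,3-oxazolidin-2-one, via mixed pivalic anhydride 27 (not isolated)
Conditions: PivCl, Et3N, THF, −20 °C; then 26, LiCl, −20 °C → rt
Reagents that add atoms: none
Why: N-acylation of the Evans auxiliary through the mixed anhydride, the LiCl/Et3N-activated oxazolidinone attacking the less hindered carbonyl.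

**Step 17 (key step)**
Reactants: 28 (4S)-4-benzyl-3-[(5R)-5-(tert-butyldimethylsilyloxy)-6-methylhept-6-enoyl]-1,3-oxazolidin-2-one; 16 (4E,8E)-10-(2,5-dimethoxy-3-methylphenyl)-4,8-dimethyldeca-4,8-dienal
Product: 31 (4S)-4-benzyl-3-[(2S,3R,6E,10E)-2-[(3R)-3-(tert-butyldimethylsilyloxy)-4-methylpent-4-en-1-yl]-12-(2,5-dimethoxy-3-methylphenyl)-3-hydroxy-6,10-dimethyldodeca-6,10-dienoyl]-1,3-oxazolidin-2-one, via Z-boron enolate 29 (not isolated), via boron aldolate 30 (not isolated)
Conditions: n-Bu2BOTf, i-Pr2NEt, CH2Cl2, 0 °C; 16, −78 → 0 °C; pH 7 buffer, MeOH, 30% H2O2, 0 °C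
Reagents that add atoms: none
Why: Evans syn-aldol reaction, in which the (Z)-boron enolate reacts through a Zimmerman–Traxler chair on the face away from the benzyl group to give the 2,3-syn (2S,3R) adduct with high diastereoselectivity.

**Step 18**
Reactants: 31 (the syn-aldol adduct)
Product: 33 (3S,6R)-3-[(1R,4E,8E)-10-(2,5-dimethoxy-3-methylphenyl)-1-hydroxy-4,8-dimethyldeca-4,8-dien-1-yl]-6-(prop-1-en-2-yl)oxan-2-one, via desilylated hydroxy imide 32 (not isolated)
Conditions: HF·pyridine, pyridine/THF, 0 °C → rt; NaHCO3 work-up; then Et3N, DMAP (cat.), CH2Cl2, rt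
Reagents that add atoms: none
Why: Fluoride desilylation frees the δ-hydroxyl, which attacks the activated exocyclic imide carbonyl (intramolecular transacylation, six-membered lactonisation) and expels the auxiliary without touching any stereocentre.

**Step 19**
Reactants: 33 (the syn-β-hydroxy lactone)
Product: 35 (3Z,6R)-3-[(4E,8E)-10-(2,5-dimethoxy-3-methylphenyl)-4,8-dimethyldeca-4,8-dien-1-ylidene]-6-(prop-1-en-2-yl)oxan-2-one, via O-alkyl isourea 34 (not isolated)
Conditions: DCC (3 equiv), CuCl (0.3 equiv), toluene, 80 °C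
Reagents that add atoms: none
Why: Copper-catalysed carbodiimide dehydration is a stereospecific syn (Ei-type) elimination, so loss of C3–H and the isourea oxygen from the same side of the syn-aldol places the chain cis to the lactone carbonyl, giving the (Z)-alkylidene.

**Step 20**
Reactants: 35 (the Z-alkylidene lactone dimethyl ether)
Product: 36 (3Z,6R)-3-[(4E,8E)-4,8-dimethyl-10-(5-methyl-3,6-dioxocyclohexa-1,4-dien-1-yl)deca-4,8-dien-1-ylidene]-6-(prop-1-en-2-yl)oxan-2-one
Conditions: CAN (2.5 equiv), MeCN/H2O, 0 °C, 20 min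
Reagents that add atoms: water, O
Why: Cerium(IV) oxidative demethylation of the hydroquinone dimethyl ether (water adds to the oxidised ring and methanol leaves) gives the p-quinone faster than any reaction of the alkenes or the lactone.

## Compound list

1 | o-cresol (2-methylphenol) | Cc1ccccc1O | starting material
2 | 2,4-dibromo-6-methylphenol | Cc1cc(Br)cc(Br)c1O | intermediate
3 | 2-bromo-6-methyl-1,4-benzoquinone | CC1=CC(=O)C=C(Br)C1=O | intermediate
4 | 2-bromo-6-methylbenzene-1,4-diol | Cc1cc(O)cc(Br)c1O | intermediate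
5 | 1-bromo-2,5-dimethoxy-3-methylbenzene | COc1cc(C)c(OC)c(Br)c1 | intermediate
6 | (2E,6E)-farnesol | CC(C)=CCC/C(C)=C/CC/C(C)=C/CO | starting material
7 | (2E,6E)-farnesyl acetate | CC(C)=CCC/C(C)=C/CC/C(C)=C/COC(C)=O | intermediate
8 | (2E,6E)-10-bromo-11-hydroxy-3,7,11-trimethyldodeca-2,6-dien-1-yl acetate (racemic) | CC(C)(O)C(Br)CC/C(C)=C/CC/C(C)=C/COC(C)=O | intermediate
9 | (2E,6E)-10,11-epoxy-3,7,11-trimethyldodeca-2,6-dien-1-yl acetate (racemic; in situ) | CC1(C)OC1CC/C(C)=C/CC/C(C)=C/COC(C)=O | intermediate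
10 | (2E,6E)-10,11-epoxy-3,7,11-trimethyldodeca-2,6-dien-1-ol (racemic) | CC1(C)OC1CC/C(C)=C/CC/C(C)=C/CO | intermediate
11 | (2E,6E)-10,11-epoxy-3,7,11-trimethyldodeca-2,6-dien-1-yl methanesulfonate (racemic; in situ) | CC1(C)OC1CC/C(C)=C/CC/C(C)=C/COS(C)(=O)=O | intermediate
12 | (2E,6E)-1-bromo-10,11-epoxy-3,7,11-trimethyldodeca-2,6-diene (racemic) | CC1(C)OC1CC/C(C)=C/CC/C(C)=C/CBr | intermediate
13 | (2,5-dimethoxy-3-methylphenyl)lithium (in situ) | [Li]c1cc(OC)cc(C)c1OC | intermediate
14 | (2,5-dimethoxy-3-methylphenyl)copper (in situ) | [Cu]c1cc(OC)cc(C)c1OC | intermediate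
15 | 1-[(2E,6E)-10,11-epoxy-3,7,11-trimethyldodeca-2,6-dien-1-yl]-2,5-dimethoxy-3-methylbenzene (racemic) | CC1(C)OC1CC/C(C)=C/CC/C(C)=C/Cc1cc(OC)cc(C)c1OC | intermediate
16 | (4E,8E)-10-(2,5-dimethoxy-3-methylphenyl)-4,8-dimethyldeca-4,8-dienal | O=CCC/C(C)=C/CC/C(C)=C/Cc1cc(OC)cc(C)c1OC | intermediate
17 | methyl 5-chloro-5-oxopentanoate | COC(=O)CCCC(=O)Cl | starting material
18 | methyl 5-[methoxy(methyl)amino]-5-oxopentanoate | COC(=O)CCCC(=O)N(C)OC | intermediate
19 | isopropenylmagnesium bromide | C=C(C)[Mg]Br | starting material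
20 | bromomagnesium hemiaminal chelate of 18 and 19 (in situ) | COC(=O)CCCC(O[Mg]Br)(N(C)OC)C(C)=C | intermediate
21 | methyl 6-methyl-5-oxohept-6-enoate | COC(=O)CCCC(=O)C(C)=C | intermediate
22 | methyl (5R)-5-(1,3,2-benzodioxaborol-2-yloxy)-6-methylhept-6-enoate (in situ) | COC(=O)CCC[C@@H](OB1Oc2ccccc2O1)C(C)=C | intermediate
23 | methyl (5R)-5-hydroxy-6-methylhept-6-enoate | COC(=O)CCC[C@@H](O)C(C)=C | intermediate
24 | methyl (5R)-5-(tert-butyldimethylsilyloxy)-6-methylhept-6-enoate | COC(=O)CCC[C@@H](O[Si](C)(C)C(C)(C)C)C(C)=C | intermediate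
25 | (5R)-5-(tert-butyldimethylsilyloxy)-6-methylhept-6-enoic acid | OC(=O)CCC[C@@H](O[Si](C)(C)C(C)(C)C)C(C)=C | intermediate
26 | (4S)-4-benzyl-1,3-oxazolidin-2-one | O=C1N[C@@H](Cc2ccccc2)CO1 | starting material
27 | mixed pivalic anhydride of 25 (in situ) | CC(C)(C)C(=O)OC(=O)CCC[C@@H](O[Si](C)(C)C(C)(C)C)C(C)=C | intermediate
28 | (4S)-4-benzyl-3-[(5R)-5-(tert-butyldimethylsilyloxy)-6-methylhept-6-enoyl]-1,3-oxazolidin-2-one | O=C1OC[C@H](Cc2ccccc2)N1C(=O)CCC[C@@H](O[Si](C)(C)C(C)(C)C)C(C)=C | intermediate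
29 | (Z)-dibutylboron enolate of 28 (in situ) | CCCCB(CCCC)O/C(=C\CC[C@@H](O[Si](C)(C)C(C)(C)C)C(C)=C)N1[C@@H](Cc2ccccc2)COC1=O | intermediate
30 | O-dibutylboryl aldolate of 31 (in situ) | O=C1OC[C@H](Cc2ccccc2)N1C(=O)[C@@H](CC[C@@H](O[Si](C)(C)C(C)(C)C)C(C)=C)[C@H](OB(CCCC)CCCC)CC/C(C)=C/CC/C(C)=C/Cc3cc(OC)cc(C)c3OC | intermediate
31 | (4S)-4-benzyl-3-[(2S,3R,6E,10E)-2-[(3R)-3-(tert-butyldimethylsilyloxy)-4-methylpent-4-en-1-yl]-12-(2,5-dimethoxy-3-methylphenyl)-3-hydroxy-6,10-dimethyldodeca-6,10-dienoyl]-1,3-oxazolidin-2-one | O=C1OC[C@H](Cc2ccccc2)N1C(=O)[C@@H](CC[C@@H](O[Si](C)(C)C(C)(C)C)C(C)=C)[C@H](O)CC/C(C)=C/CC/C(C)=C/Cc3cc(OC)cc(C)c3OC | intermediate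
32 | (4S)-4-benzyl-3-[(2S,3R,6E,10E)-12-(2,5-dimethoxy-3-methylphenyl)-3-hydroxy-2-[(3R)-3-hydroxy-4-methylpent-4-en-1-yl]-6,10-dimethyldodeca-6,10-dienoyl]-1,3-oxazolidin-2-one (in situ) | O=C1OC[C@H](Cc2ccccc2)N1C(=O)[C@@H](CC[C@@H](O)C(C)=C)[C@H](O)CC/C(C)=C/CC/C(C)=C/Cc3cc(OC)cc(C)c3OC | intermediate
33 | (3S,6R)-3-[(1R,4E,8E)-10-(2,5-dimethoxy-3-methylphenyl)-1-hydroxy-4,8-dimethyldeca-4,8-dien-1-yl]-6-(prop-1-en-2-yl)oxan-2-one | C=C(C)[C@H]1CC[C@@H]([C@H](O)CC/C(C)=C/CC/C(C)=C/Cc2cc(OC)cc(C)c2OC)C(=O)O1 | intermediate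
34 | O-alkyl-N,N'-dicyclohexylisourea of 33 (in situ) | C=C(C)[C@H]1CC[C@@H]([C@H](OC(=NC2CCCCC2)NC3CCCCC3)CC/C(C)=C/CC/C(C)=C/Cc4cc(OC)cc(C)c4OC)C(=O)O1 | intermediate
35 | (3Z,6R)-3-[(4E,8E)-10-(2,5-dimethoxy-3-methylphenyl)-4,8-dimethyldeca-4,8-dien-1-ylidene]-6-(prop-1-en-2-yl)oxan-2-one | C=C(C)[C@H]1CC/C(=C/CC/C(C)=C/CC/C(C)=C/Cc2cc(OC)cc(C)c2OC)C(=O)O1 | intermediate
36 | (3Z,6R)-3-[(4E,8E)-4,8-dimethyl-10-(5-methyl-3,6-dioxocyclohexa-1,4-dien-1-yl)deca-4,8-dien-1-ylidene]-6-(prop-1-en-2-yl)oxan-2-one (CNP0305496.1) | C=C(C)[C@H]1CC/C(=C/CC/C(C)=C/CC/C(C)=C/CC2=CC(=O)C=C(C)C2=O)C(=O)O1 | target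

## Summary

Total step count: 20.
Longest linear sequence: 10 steps (for example steps 11–20 from 17; the branches from 1 and from 6 are also 10).

Three steps most likely to fail:

**Step 19 (syn-dehydration).** The risk is leakage to the more stable E-alkylidene through an E1cB pathway. The fallback swaps syn-aldol/syn-elimination for anti-aldol/anti-elimination and sets out from 28 and 16. The boron enolate 29 is added to 16 precomplexed with Et2AlCl (Heathcock open-transition-state variant), giving the anti-aldol imide (4S)-4-benzyl-3-[(2R,3R,6E,10E)-2-[(3R)-3-(tert-butyldimethylsilyloxy)-4-methylpent-4-en-1-yl]-12-(2,5-dimethoxy-3-methylphenyl)-3-hydroxy-6,10-dimethyldodeca-6,10-dienoyl]-1,3-oxazolidin-2-one F5; the 2R,3R assignment is from the usual model for this variant and only the anti relationship matters. HF·pyridine then Et3N/DMAP as in step 18 leads through the desilylated anti hydroxy imide F6 (not isolated) to the anti hydroxy lactone (3R,6R)-3-[(1R,4E,8E)-10-(2,5-dimethoxy-3-methylphenyl)-1-hydroxy-4,8-dimethyldeca-4,8-dien-1-yl]-6-(prop-1-en-2-yl)oxan-2-one F7. Martin sulfurane (CH2Cl2, 0 °C) then effects an E2 anti-elimination, which again places the chain cis to the carbonyl, and the route is rejoined at 35.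

**Step 13 (CBS reduction of an isopropenyl ketone).** The risks are modest ee and competing 1,4-reduction by catecholborane. The fallback replaces asymmetric reduction by kinetic resolution and sets out from 21. Luche reduction (NaBH4, CeCl3·7H2O, MeOH, −40 °C) gives racemic methyl 5-hydroxy-6-methylhept-6-enoate F1. Sharpless kinetic resolution (Ti(OiPr)4, L-(+)-DIPT, 0.6 equiv TBHP, 4 Å MS, CH2Cl2, −20 °C) epoxidises the (S)-enantiomer to the erythro epoxy alcohol methyl (5S)-5-hydroxy-5-[(2R)-2-methyloxiran-2-yl]pentanoate F2, which is removed by chromatography. The unreacted (R)-alcohol is 23, where the route is rejoined.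

**Step 18 (one-pot desilylation and transacylation).** The risks are sluggish attack of the hindered allylic δ-hydroxyl on the imide and retro-aldol under base. The fallback removes the auxiliary hydrolytically first and sets out from 31. LiOH/H2O2 (THF/H2O, 0 °C) gives (2S,3R,6E,10E)-2-[(3R)-3-(tert-butyldimethylsilyloxy)-4-methylpent-4-en-1-yl]-12-(2,5-dimethoxy-3-methylphenyl)-3-hydroxy-6,10-dimethyldodeca-6,10-dienoic acid F3. HF·pyridine then gives the dihydroxy acid (2S,3R,6E,10E)-12-(2,5-dimethoxy-3-methylphenyl)-3-hydroxy-2-[(3R)-3-hydroxy-4-methylpent-4-en-1-yl]-6,10-dimethyldodeca-6,10-dienoic acid F4. Acid-catalysed lactonisation (PPTS, CH2Cl2, rt) closes the six-membered ring in preference to the β-lactone and rejoins the route at 33.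

## Further compounds

F1 | step 13 | rac-methyl 5-hydroxy-6-methylhept-6-enoate | COC(=O)CCCC(O)C(C)=C
F2 | step 13 | methyl (5S)-5-hydroxy-5-[(2R)-2-methyloxiran-2-yl]pentanoate | COC(=O)CCC[C@H](O)[C@@]1(C)CO1
F3 | step 18 | (2S,3R,6E,10E)-2-[(3R)-3-(tert-butyldimethylsilyloxy)-4-methylpent-4-en-1-yl]-12-(2,5-dimethoxy-3-methylphenyl)-3-hydroxy-6,10-dimethyldodeca-6,10-dienoic acid | OC(=O)[C@@H](CC[C@@H](O[Si](C)(C)C(C)(C)C)C(C)=C)[C@H](O)CC/C(C)=C/CC/C(C)=C/Cc1cc(OC)cc(C)c1OC
F4 | step 18 | (2S,3R,6E,10E)-12-(2,5-dimethoxy-3-methylphenyl)-3-hydroxy-2-[(3R)-3-hydroxy-4-methylpent-4-en-1-yl]-6,10-dimethyldodeca-6,10-dienoic acid | OC(=O)[C@@H](CC[C@@H](O)C(C)=C)[C@H](O)CC/C(C)=C/CC/C(C)=C/Cc1cc(OC)cc(C)c1OC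
F5 | step 19 | (4S)-4-benzyl-3-[(2R,3R,6E,10E)-2-[(3R)-3-(tert-butyldimethylsilyloxy)-4-methylpent-4-en-1-yl]-12-(2,5-dimethoxy-3-methylphenyl)-3-hydroxy-6,10-dimethyldodeca-6,10-dienoyl]-1,3-oxazolidin-2-one | O=C1OC[C@H](Cc2ccccc2)N1C(=O)[C@H](CC[C@@H](O[Si](C)(C)C(C)(C)C)C(C)=C)[C@H](O)CC/C(C)=C/CC/C(C)=C/Cc3cc(OC)cc(C)c3OC
F6 | step 19 | (4S)-4-benzyl-3-[(2R,3R,6E,10E)-12-(2,5-dimethoxy-3-methylphenyl)-3-hydroxy-2-[(3R)-3-hydroxy-4-methylpent-4-en-1-yl]-6,10-dimethyldodeca-6,10-dienoyl]-1,3-oxazolidin-2-one | O=C1OC[C@H](Cc2ccccc2)N1C(=O)[C@H](CC[C@@H](O)C(C)=C)[C@H](O)CC/C(C)=C/CC/C(C)=C/Cc3cc(OC)cc(C)c3OC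
F7 | step 19 | (3R,6R)-3-[(1R,4E,8E)-10-(2,5-dimethoxy-3-methylphenyl)-1-hydroxy-4,8-dimethyldeca-4,8-dien-1-yl]-6-(prop-1-en-2-yl)oxan-2-one | C=C(C)[C@H]1CC[C@H]([C@H](O)CC/C(C)=C/CC/C(C)=C/Cc2cc(OC)cc(C)c2OC)C(=O)O1
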